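The pyran ring of the 2H-chromene is cut at C3=C4. The quaternary stereocentre C2 (bonded to O1, CH3, ring carbon C3 and chain carbon C1′) then becomes the prochiral carbon of an aryl divinylcarbinyl ether, because the ring C3=C4 unit and the C1′–C2′ chain stub are both vinyl groups before cyclisation. One chiral molybdenum alkylidene closes the pyran ring onto the ortho-styrene, forms C3=C4 and fixes C2 as (S) in a single ring-closing metathesis. The precursor is a 1-(3-methylpenta-1,4-dien-3-yloxy)-2-vinylbenzene with a silyl-protected oxygen para to the ether. The surviving vinyl group is extended by hydroboration and sp3–sp2 coupling with an E-alkenyl iodide made from dihydro-β-ionone.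

Key step: step 5

Remark (catalyst): the sense of induction of the chiral Mo complex on 8 cannot be predicted with confidence; step 5 is run with whichever antipode delivers (S)-9, to be identified in a pilot run.

Remark (protecting group): the C6 oxygen is carried as a triisopropylsilyl ether, so the phenol is freed by fluoride and not by acid, which could ionise the C2–O1 allylic ether; the silyl ether also offers no Lewis-basic site to Mo. Compounds 7 and 8 are tertiary allyl aryl ethers and are kept below 40 °C.

Step 1
Reactants: 1 2-fluoro-5-hydroxybenzaldehyde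
Product: 2 2-fluoro-5-[(triisopropylsilyl)oxy]benzaldehyde
Conditions: TIPSCl (1.1 equiv), imidazole (2.2 equiv), CH2Cl2, 0 °C → rt
Reagents that add atoms: triisopropylsilyl chloride, CC(C)[Si](Cl)(C(C)C)C(C)C
Why: Imidazole-promoted O-silylation of a phenol, which should leave the aldehyde and the C–F bond untouched and removes the acidic OH that would otherwise give a phenoxide and shut down the later fluoride displacement.

Step 2
Reactants: 3 ethyl acetate; 4 vinylmagnesium bromide
Product: 6 3-methylpenta-1,4-dien-3-ol, via but-3-en-2-one 5 (not isolated)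
Conditions: 4 (2.3 equiv, 1 M in THF), THF, 0 °C → rt; sat. aq NH4Cl; distillation under reduced pressure
Reagents that add atoms: none
Why: Double Grignard addition to an ester, in which the first adduct collapses to the enone and the hard vinyl nucleophile should add 1,2 to it faster than to the ester; the buffered work-up avoids acid-induced allylic transposition of the bis-allylic tertiary alcohol.

Step 3
Reactants: 6 3-methylpenta-1,4-dien-3-ol; 2 2-fluoro-5-[(triisopropylsilyl)oxy]benzaldehyde
Product: 7 2-[(3-methylpenta-1,4-dien-3-yl)oxy]-5-[(triisopropylsilyl)oxy]benzaldehyde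
Conditions: 6 (1.5 equiv), KH (1.4 equiv), THF, 0 °C; then 2, 0 °C → rt, not above 40 °C; pH 7 buffer
Reagents that add atoms: none
Why: Nucleophilic aromatic substitution by addition–elimination, the tertiary potassium alkoxide adding at the C–F carbon ortho to the formyl group; THF without crown ether or dipolar cosolvent keeps the alkoxide and the KF formed from attacking the aryl silyl ether, and the low temperature avoids aromatic Claisen rearrangement.

Step 4
Reactants: 7 2-[(3-methylpenta-1,4-dien-3-yl)oxy]-5-[(triisopropylsilyl)oxy]benzaldehyde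
Product: 8 triisopropyl{4-[(3-methylpenta-1,4-dien-3-yl)oxy]-3-vinylphenoxy}silane
Conditions: Ph3PCH3Br (1.5 equiv), KHMDS (1.4 equiv), THF, 0 °C; then 7, 0 °C → rt; filtration through basic alumina
Reagents that add atoms: methyltriphenylphosphonium bromide, C[P+](c1ccccc1)(c1ccccc1)c1ccccc1.[Br-]
Why: Wittig methylenation of an aryl aldehyde with the non-stabilised ylide; the ether carbon carries no hydrogen and the silyl ether meets no free alkoxide, so nothing else should react.

Step 5
Reactants: 8 triisopropyl{4-[(3-methylpenta-1,4-dien-3-yl)oxy]-3-vinylphenoxy}silane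
Product: 9 (S)-triisopropyl[(2-methyl-2-vinyl-2H-chromen-6-yl)oxy]silane
Conditions: 5 mol % Mo(N-2,6-i-Pr2C6H3)(CHCMe2Ph)[3,3′-bis(2,4,6-i-Pr3C6H2)-1,1′-binaphthyl-2,2′-diolate]·THF (the enantiomer that gives (S)-9), C6H6 (0.05 M), 22 °C, N2 (glovebox), vented to remove C2H4
Reagents that add atoms: none
Why: The Mo alkylidene exchanges first with the only unhindered alkene, the styrene, to give a Mo benzylidene at C4; this adds to one of the two vinyl groups on C2 in a [2+2] step, and cycloreversion of the molybdacyclobutane forms C3=C4 and leaves Mo=CH2, which carries the chain. The closest known reaction type is the Mo-catalysed asymmetric ring-closing metathesis that desymmetrises trienes to six-membered unsaturated cyclic tertiary ethers, for which biaryl-diolate imido alkylidenes of this kind are the established catalysts. The pyran ring (O1–C2–C3=C4–C4a–C8a) closes by intramolecular olefin metathesis, a six-membered ring closure with loss of ethylene. C2 becomes stereogenic because only one of its two enantiotopic vinyl groups enters the ring, and the choice is made by the chiral diolate and the imido ligand, which sense how CH3 and the aryloxy oxygen on C2 are placed in the two diastereomeric molybdacyclobutanes. The step needs enantiotopic-group selectivity and ring closure in preference to oligomerisation; the substrate secures this by offering a single accessible initiation site, no alternative ring size (the two vinyl groups cannot close on each other) and a remaining vinyl group on a fully substituted carbon that is too hindered to dimerise. Removal of ethylene keeps Mo=CH2 from reopening C3=C4 and so should protect the enantiomeric ratio once it is set.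

Step 6
Reactants: 10 dihydro-β-ionone [4-(2,6,6-trimethylcyclohex-1-en-1-yl)butan-2-one]
Product: 12 2-(but-3-yn-1-yl)-1,3,3-trimethylcyclohex-1-ene, via enol diethyl phosphate 11 (not isolated)
Conditions: LDA (1.05 equiv, commercial solution), THF, −78 °C; ClP(O)(OEt)2, −78 °C → rt; LDA (2.3 equiv), −78 °C → rt; aq NH4Cl
Reagents that add atoms: none
Why: Enol phosphate route from a methyl ketone to a terminal alkyne: kinetic deprotonation at CH3, O-phosphorylation and LDA-induced β-elimination of diethyl phosphate, the alkyne being held as its lithium acetylide until work-up so that it cannot isomerise.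

Step 7
Reactants: 12 2-(but-3-yn-1-yl)-1,3,3-trimethylcyclohex-1-ene
Product: 14 (E)-2-(4-iodo-3-methylbut-3-en-1-yl)-1,3,3-trimethylcyclohex-1-ene, via alkenyldimethylalane 13 (not isolated)
Conditions: Me3Al (2.5 equiv), Cp2ZrCl2 (0.25 equiv), CH2Cl2, 0 °C → rt; then I2, THF, −30 → 0 °C
Reagents that add atoms: trimethylaluminium, C[Al](C)C; iodine, II
Why: Zirconium-catalysed syn-carboalumination of the terminal alkyne places CH3 on the internal carbon and Al on the terminus, and iododealumination with retention should give the E-iodide; the tetrasubstituted ring alkene is inert.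

Step 8
Reactants: 9 (S)-triisopropyl[(2-methyl-2-vinyl-2H-chromen-6-yl)oxy]silane; 14 (E)-2-(4-iodo-3-methylbut-3-en-1-yl)-1,3,3-trimethylcyclohex-1-ene
Product: 16 (S)-triisopropyl({2-methyl-2-[(E)-4-methyl-6-(2,6,6-trimethylcyclohex-1-en-1-yl)hex-3-en-1-yl]-2H-chromen-6-yl}oxy)silane, via B-alkyl-9-BBN adduct 15 (not isolated)
Conditions: 9-BBN (1.2 equiv), THF, 0 °C → rt; then 14 (1.2 equiv), 5 mol % Pd(dppf)Cl2·CH2Cl2, 5 mol % AsPh3, 3 M aq K3PO4, DMF, rt, degassed
Reagents that add atoms: none
Why: Anti-Markovnikov hydroboration of the monosubstituted vinyl group by bulky 9-BBN (the cis-disubstituted C3=C4 is far slower), then B-alkyl Suzuki–Miyaura coupling with the alkenyl iodide with retention of alkene geometry; C2 takes no part and keeps its configuration.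

Step 9
Reactants: 16 (S)-triisopropyl({2-methyl-2-[(E)-4-methyl-6-(2,6,6-trimethylcyclohex-1-en-1-yl)hex-3-en-1-yl]-2H-chromen-6-yl}oxy)silane
Product: 17 (S)-2-methyl-2-[(E)-4-methyl-6-(2,6,6-trimethylcyclohex-1-en-1-yl)hex-3-en-1-yl]-2H-chromen-6-ol
Conditions: TBAF (1.1 equiv), THF, 0 °C, Ar; sat. aq NH4Cl
Reagents that add atoms: none
Why: Fluoride-induced cleavage of the aryl silyl ether driven by Si–F bond formation; the non-acidic medium leaves the C2–O1 allylic ether and the three alkenes alone, so the configuration at C2 and the E geometry should be retained.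

Compound list
1 | 2-fluoro-5-hydroxybenzaldehyde | O=Cc1cc(O)ccc1F | starting material
2 | 2-fluoro-5-[(triisopropylsilyl)oxy]benzaldehyde | O=Cc1cc(O[Si](C(C)C)(C(C)C)C(C)C)ccc1F | intermediate
3 | ethyl acetate | CCOC(C)=O | starting material
4 | vinylmagnesium bromide | C=C[Mg]Br | starting material
5 | but-3-en-2-one | CC(=O)C=C | intermediate
6 | 3-methylpenta-1,4-dien-3-ol | C=CC(C)(O)C=C | intermediate
7 | 2-[(3-methylpenta-1,4-dien-3-yl)oxy]-5-[(triisopropylsilyl)oxy]benzaldehyde | O=Cc1cc(O[Si](C(C)C)(C(C)C)C(C)C)ccc1OC(C)(C=C)C=C | intermediate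
8 | triisopropyl{4-[(3-methylpenta-1,4-dien-3-yl)oxy]-3-vinylphenoxy}silane | C=CC(C)(C=C)Oc1ccc(O[Si](C(C)C)(C(C)C)C(C)C)cc1C=C | intermediate
9 | (S)-triisopropyl[(2-methyl-2-vinyl-2H-chromen-6-yl)oxy]silane | C=C[C@@]1(C)C=Cc2cc(O[Si](C(C)C)(C(C)C)C(C)C)ccc2O1 | intermediate
10 | dihydro-β-ionone, 4-(2,6,6-trimethylcyclohex-1-en-1-yl)butan-2-one | CC(=O)CCC1=C(C)CCCC1(C)C | starting material
11 | diethyl 4-(2,6,6-trimethylcyclohex-1-en-1-yl)but-1-en-2-yl phosphate | C=C(CCC1=C(C)CCCC1(C)C)OP(=O)(OCC)OCC | intermediate
12 | 2-(but-3-yn-1-yl)-1,3,3-trimethylcyclohex-1-ene | C#CCCC1=C(C)CCCC1(C)C | intermediate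
13 | dimethyl[(E)-2-methyl-4-(2,6,6-trimethylcyclohex-1-en-1-yl)but-1-en-1-yl]alane | C[Al](C)/C=C(\C)CCC1=C(C)CCCC1(C)C | intermediate
14 | (E)-2-(4-iodo-3-methylbut-3-en-1-yl)-1,3,3-trimethylcyclohex-1-ene | I/C=C(\C)CCC1=C(C)CCCC1(C)C | intermediate
15 | (S)-{[2-(2-(9-borabicyclo[3.3.1]nonan-9-yl)ethyl)-2-methyl-2H-chromen-6-yl]oxy}triisopropylsilane | B1(CC[C@@]3(C)C=Cc4cc(O[Si](C(C)C)(C(C)C)C(C)C)ccc4O3)C2CCCC1CCC2 | intermediate
16 | (S)-triisopropyl({2-methyl-2-[(E)-4-methyl-6-(2,6,6-trimethylcyclohex-1-en-1-yl)hex-3-en-1-yl]-2H-chromen-6-yl}oxy)silane | CC1=C(CC/C(C)=C/CC[C@@]2(C)C=Cc3cc(O[Si](C(C)C)(C(C)C)C(C)C)ccc3O2)C(C)(C)CCC1 | intermediate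
17 | (S)-2-methyl-2-[(E)-4-methyl-6-(2,6,6-trimethylcyclohex-1-en-1-yl)hex-3-en-1-yl]-2H-chromen-6-ol | CC1=C(CC/C(C)=C/CC[C@@]2(C)C=Cc3cc(O)ccc3O2)C(C)(C)CCC1 | target

Total step count: 9.
Longest linear sequence: 6 steps (step 1 or step 2, then steps 3, 4, 5, 8 and 9).

Steps most likely to fail

Step 5. The diolate pocket may discriminate poorly between the two enantiotopic vinyl groups, Mo=CH2 may reopen the product and level the enantiomeric ratio, or traces of protic or carbonyl impurities may destroy the alkylidene before turnover. The fallback replaces asymmetric catalysis by racemic ring closure and resolution. It sets out from 8, which an achiral second-generation ruthenium benzylidene (NHC ligand, 2–5 mol %, CH2Cl2, 35 °C) should close to racemic triisopropyl[(2-methyl-2-vinyl-2H-chromen-6-yl)oxy]silane F1. Preparative chromatography on a polysaccharide chiral stationary phase would then separate the enantiomers. The (S)-enantiomer is 9, where the route is rejoined, and (R)-triisopropyl[(2-methyl-2-vinyl-2H-chromen-6-yl)oxy]silane F2 is set aside.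

Step 3. Addition of the hindered alkoxide to a ring deactivated by the para silyloxy group may be slow. Attack at the formyl group with hydride-transfer disproportionation, silyl transfer to alkoxide or fluoride, or Claisen rearrangement on warming could then take over. The fallback brings the C6 oxygen in after the displacement. It sets out from 6 and purchased 5-bromo-2-fluorobenzaldehyde (O=Cc1cc(Br)ccc1F), in which the para substituent accelerates the displacement and no silyl ether is present. KH in THF at 0 °C → rt should give 5-bromo-2-[(3-methylpenta-1,4-dien-3-yl)oxy]benzaldehyde F3. Wittig methylenation as in step 4 should give 4-bromo-1-[(3-methylpenta-1,4-dien-3-yl)oxy]-2-vinylbenzene F4. Bromine–lithium exchange (n-BuLi, THF, −78 °C) and B(OMe)3 should give dimethyl {4-[(3-methylpenta-1,4-dien-3-yl)oxy]-3-vinylphenyl}boronate F5 (not isolated). Oxidation in the same flask (aq NaOH, H2O2, 0 °C) should give 4-[(3-methylpenta-1,4-dien-3-yl)oxy]-3-vinylphenol F6. Silylation with TIPSCl and imidazole then gives 8, where the route is rejoined.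

Step 8. Transfer of the alkyl group from the hindered borate to palladium may be slow, so that protodeboronation, β-hydride elimination or reduction of the alkenyl iodide compete. The fallback replaces the organoborane by an organozinc reagent. It sets out from 9, which is hydroborated as in step 8 to 15 and then oxidised (NaBO3·4H2O, THF/H2O) to (S)-2-{2-methyl-6-[(triisopropylsilyl)oxy]-2H-chromen-2-yl}ethan-1-ol F7. I2, PPh3 and imidazole should give (S)-{[2-(2-iodoethyl)-2-methyl-2H-chromen-6-yl]oxy}triisopropylsilane F8. Insertion of activated zinc dust (THF/DMA, 40 °C) should give (S)-(2-{2-methyl-6-[(triisopropylsilyl)oxy]-2H-chromen-2-yl}ethyl)zinc iodide F9 (not isolated). Negishi coupling with 14 (Pd(dppf)Cl2, rt) should give 16, where the route is rejoined.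

Further compounds
F1 | step 5 | rac-triisopropyl[(2-methyl-2-vinyl-2H-chromen-6-yl)oxy]silane | C=CC1(C)C=Cc2cc(O[Si](C(C)C)(C(C)C)C(C)C)ccc2O1
F2 | step 5 | (R)-triisopropyl[(2-methyl-2-vinyl-2H-chromen-6-yl)oxy]silane | C=C[C@]1(C)C=Cc2cc(O[Si](C(C)C)(C(C)C)C(C)C)ccc2O1
F3 | step 3 | 5-bromo-2-[(3-methylpenta-1,4-dien-3-yl)oxy]benzaldehyde | O=Cc1cc(Br)ccc1OC(C)(C=C)C=C
F4 | step 3 | 4-bromo-1-[(3-methylpenta-1,4-dien-3-yl)oxy]-2-vinylbenzene | C=CC(C)(C=C)Oc1ccc(Br)cc1C=C
F5 | step 3 | dimethyl {4-[(3-methylpenta-1,4-dien-3-yl)oxy]-3-vinylphenyl}boronate | COB(OC)c1ccc(OC(C)(C=C)C=C)c(C=C)c1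
F6 | step 3 | 4-[(3-methylpenta-1,4-dien-3-yl)oxy]-3-vinylphenol | C=CC(C)(C=C)Oc1ccc(O)cc1C=C
F7 | step 8 | (S)-2-{2-methyl-6-[(triisopropylsilyl)oxy]-2H-chromen-2-yl}ethan-1-ol | OCC[C@@]1(C)C=Cc2cc(O[Si](C(C)C)(C(C)C)C(C)C)ccc2O1
F8 | step 8 | (S)-{[2-(2-iodoethyl)-2-methyl-2H-chromen-6-yl]oxy}triisopropylsilane | ICC[C@@]1(C)C=Cc2cc(O[Si](C(C)C)(C(C)C)C(C)C)ccc2O1
F9 | step 8 | (S)-(2-{2-methyl-6-[(triisopropylsilyl)oxy]-2H-chromen-2-yl}ethyl)zinc iodide | I[Zn]CC[C@@]1(C)C=Cc2cc(O[Si](C(C)C)(C(C)C)C(C)C)ccc2O1
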